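**Retrosynthetic overview**

1. Feature: in each outer ring the methoxy-bearing carbon C6 lies ortho to the butanoyl-bearing carbon C1 and next to C5–CH3. Without that oxygen each outer ring is a 2,4-dioxygenated 5-methylphenyl ketone with one ortho C–H (C6–H) and one nucleophilic CH (C3).
2. Endgame: agrimol B ⇐ hepta-O-benzyl trimer with both outer ketones masked as (E)-O-methyl oximes (oxime exchange, then hydrogenolysis of seven benzyl ethers).
3. Key disconnection: both aryl C6–OMe bonds ⇐ two C6–H bonds, formed in one operation by oxime-ether-directed C–H methoxylation with Pd(OAc)2.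
4. Trimer ⇐ two ArCH2–Ar bonds between C3 of a 4-O-benzyl resorcinol Mannich base (through its o-quinone methide) and C3/C5 of (S)-2-methylbutanoylphloroglucinol. The benzyl ethers are installed in two stages: one per outer ring on the monomer, the remaining five on the trimer.
5. No ring is formed at any stage: the three benzene rings come from the starting phenols and the single stereocentre is bought with (S)-2-methylbutanoic acid.

Key step: step 8

Remark: outer-ring positions are numbered C1 (ketone or oxime carbon attached), C2 (O), C3 (bridge), C4 (O), C5 (CH3), C6 (H, later OMe), and the monomer names use this numbering. The (E) oxime geometry set in step 3 is assumed to persist through the non-acidic steps 4 to 7.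

**Route**

Step 1
Reactants: 1 4-methylresorcinol; 2 butanoic acid
Product: 3 1-(2,4-dihydroxy-5-methylphenyl)butan-1-one
Conditions: ZnCl2 (1.5 equiv), 2 (3 equiv, neat), 130 °C; then 1 M HCl
Reagents that add atoms: none
Why: Nencki reaction (ZnCl2-promoted Friedel–Crafts C-acylation of a resorcinol by a carboxylic acid): the acyl group should enter at C6 of 1, para to one hydroxyl and ortho to the other, and the chelated o-hydroxy ketone formed resists a second acylation.

Step 2
Reactants: 3 1-(2,4-dihydroxy-5-methylphenyl)butan-1-one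
Product: 4 1-[4-(benzyloxy)-2-hydroxy-5-methylphenyl]butan-1-one
Conditions: BnBr (1.05 equiv), K2CO3 (1.2 equiv), acetone, reflux
Reagents that add atoms: benzyl bromide, BrCc1ccccc1
Why: Williamson ether synthesis with site selection by acidity and hydrogen bonding: the C4 hydroxyl para to the ketone is the more acidic and is free, whereas the C2 hydroxyl is held in a chelate with the carbonyl oxygen, so one equivalent of benzyl bromide should give the 4-O-benzyl ether only.

Step 3
Reactants: 4 1-[4-(benzyloxy)-2-hydroxy-5-methylphenyl]butan-1-one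
Product: 5 (E)-1-[4-(benzyloxy)-2-hydroxy-5-methylphenyl]butan-1-one O-methyl oxime
Conditions: MeONH2·HCl, NaOAc, EtOH/H2O, 70 °C
Reagents that add atoms: O-methylhydroxylamine hydrochloride, CON.Cl
Why: Condensation of a ketone with O-methylhydroxylamine to an oxime ether: the C2 hydroxyl hydrogen-bonds to the imine nitrogen, which should favour the (E) isomer (OMe anti to the ring, lone pair toward the ring) that the directed palladation of step 8 needs.

Step 4
Reactants: 5 (E)-1-[4-(benzyloxy)-2-hydroxy-5-methylphenyl]butan-1-one O-methyl oxime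
Product: 6 (E)-1-{4-(benzyloxy)-3-[(dimethylamino)methyl]-2-hydroxy-5-methylphenyl}butan-1-one O-methyl oxime
Conditions: 40% aq. Me2NH, 37% aq. CH2O, EtOH, 70 °C
Reagents that add atoms: formaldehyde, C=O; dimethylamine, CNC
Why: Mannich reaction of a phenol: C3, ortho to the free C2 hydroxyl and to the C4 benzyloxy group, is the only activated ring CH (C6 is meta to both oxygens), so a single dimethylaminomethyl group should enter there.

Step 5
Reactants: 7 (S)-2-methylbutanoic acid; 8 phloroglucinol
Product: 10 (S)-2-methyl-1-(2,4,6-trihydroxyphenyl)butan-1-one, via (S)-2-methylbutanoyl chloride 9 (not isolated)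
Conditions: (COCl)2, cat. DMF, CH2Cl2, 0 °C → rt; then 8, AlCl3, PhNO2/CH2Cl2, 0 → 40 °C; 1 M HCl
Reagents that add atoms: oxalyl chloride, O=C(Cl)C(=O)Cl (supplies only the chlorine of intermediate 9)
Why: Acid chloride formation with oxalyl chloride and catalytic DMF, then AlCl3-mediated Friedel–Crafts C-acylation of phloroglucinol, which should stop at monoacylation because the acyl group deactivates the ring; the stereocentre is carried over from 7 and no base is present to enolise it (configurational integrity to be checked by chiral HPLC).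

Step 6
Reactants: 6 (E)-1-{4-(benzyloxy)-3-[(dimethylamino)methyl]-2-hydroxy-5-methylphenyl}butan-1-one O-methyl oxime (2.2 equiv); 10 (S)-2-methyl-1-(2,4,6-trihydroxyphenyl)butan-1-one
Product: 12 di-O-benzyl pentaphenolic trimer bis(O-methyl oxime), via o-quinone methide 11 (not isolated)
Conditions: 1,4-dioxane, 100 °C, N2 sweep
Reagents that add atoms: none
Why: Thermal loss of dimethylamine from the phenolic Mannich base across the C2 hydroxyl (helped by proton transfer from the acidic acylphloroglucinol) gives o-quinone methide 11, which should be captured by conjugate addition (Friedel–Crafts-type C-alkylation) at the two free ring carbons C3 and C5 of the strongly nucleophilic 10; 6 has no nucleophilic CH of its own and 10 has exactly two, so the 2:1 adduct is the expected end point.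

Step 7
Reactants: 12 di-O-benzyl pentaphenolic trimer bis(O-methyl oxime)
Product: 13 hepta-O-benzyl trimer bis(O-methyl oxime)
Conditions: BnBr (8 equiv), Cs2CO3 (8 equiv), Bu4NI (cat.), DMF, rt → 40 °C
Reagents that add atoms: benzyl bromide, BrCc1ccccc1
Why: Williamson ether synthesis: caesium phenoxides in DMF with a reactive benzylic bromide should give O-alkylation at the five remaining hydroxyls (the two outer C2 hydroxyls and the three of the central ring), including the hydrogen-bonded ones, while the oxime ethers are inert and the mild temperature spares the stereocentre α to the central ketone.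

Step 8
Reactants: 13 hepta-O-benzyl trimer bis(O-methyl oxime)
Product: 14 hepta-O-benzyl 6,6'-dimethoxy trimer bis(O-methyl oxime) (perbenzylated agrimol B bis(O-methyl oxime))
Conditions: Pd(OAc)2 (20 mol%), PhI(OAc)2 (3 equiv), MeOH/ClCH2CH2Cl (3:1), 70 °C
Reagents that add atoms: methanol, CO
Why: The nitrogen of each (E)-oxime ether binds Pd(OAc)2 and holds it at C6–H, where acetate-assisted concerted metalation–deprotonation should give a five-membered palladacycle of divalent palladium; PhI(OAc)2 in methanol then raises it to tetravalent palladium carrying methoxide, and C–O reductive elimination forms the aryl–OMe bond and returns divalent palladium. The closest known reaction type is the Pd(OAc)2-catalysed, oxime-ether-directed ortho C–H alkoxylation of aryl ketoxime ethers with a hypervalent iodine oxidant in an alcohol solvent. No ring is closed in the product (the palladacycle is transient) and no stereocentre is formed, while the remote (S) centre sees only warm, weakly acidic methanol. Site selectivity is needed and is secured because C6–H is the only aryl C–H ortho to a directing nitrogen: C2 carries a benzyloxy group, the central ketone has no oxime and no ortho C–H, and the (E) geometry turns the nitrogen lone pair toward the ring and away from the propyl chain, whose methylene C–H bonds are thereby out of reach. Chemoselectivity against oxidation of the oxygenated rings and of the two ArCH2Ar bridges is also needed, and with all seven phenols capped as benzyl ethers no quinoid oxidation is open and both bridges are shielded by flanking benzyloxy groups. Once methoxylated, each oxime is di-ortho-substituted and twisted, so it should release palladium for the second site.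

Step 9
Reactants: 14 hepta-O-benzyl 6,6'-dimethoxy trimer bis(O-methyl oxime)
Product: 15 hepta-O-benzyl agrimol B
Conditions: 37% aq. CH2O (excess), TsOH·H2O (cat.), THF/acetone, 60 °C
Reagents that add atoms: water, O
Why: Acid-catalysed transoximation: hydrolysis of the protonated oxime ethers is pulled forward by capture of the released O-methylhydroxylamine by formaldehyde, while benzyl and methyl aryl ethers should survive the sulfonic acid, every ring carbon is substituted so formaldehyde finds no site for hydroxymethylation, and with every phenol capped the bridges cannot fragment through a quinone methide.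

Step 10
Reactants: 15 hepta-O-benzyl agrimol B
Product: 16 agrimol B
Conditions: H2 (1 atm), Pd/C (10% palladium on carbon), EtOAc/MeOH, rt
Reagents that add atoms: none
Why: Catalytic hydrogenolysis of benzyl aryl ethers under neutral conditions, which should leave the aryl methyl ethers, the diarylmethane bridges, the three ketones (hydrogen-bonded once the phenols are free) and the stereocentre untouched.

**Compound list**

1 | 4-methylresorcinol | Cc1ccc(O)cc1O | starting material
2 | butanoic acid | CCCC(=O)O | starting material
3 | 1-(2,4-dihydroxy-5-methylphenyl)butan-1-one | CCCC(=O)c1cc(C)c(O)cc1O | intermediate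
4 | 1-[4-(benzyloxy)-2-hydroxy-5-methylphenyl]butan-1-one | CCCC(=O)c1cc(C)c(OCc2ccccc2)cc1O | intermediate
5 | (E)-1-[4-(benzyloxy)-2-hydroxy-5-methylphenyl]butan-1-one O-methyl oxime | CCC/C(=N\OC)c1cc(C)c(OCc2ccccc2)cc1O | intermediate
6 | (E)-1-{4-(benzyloxy)-3-[(dimethylamino)methyl]-2-hydroxy-5-methylphenyl}butan-1-one O-methyl oxime | CCC/C(=N\OC)c1cc(C)c(OCc2ccccc2)c(CN(C)C)c1O | intermediate
7 | (S)-2-methylbutanoic acid | CC[C@H](C)C(=O)O | starting material
8 | phloroglucinol | Oc1cc(O)cc(O)c1 | starting material
9 | (S)-2-methylbutanoyl chloride | CC[C@H](C)C(=O)Cl | intermediate (not isolated)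
10 | (S)-2-methyl-1-(2,4,6-trihydroxyphenyl)butan-1-one | CC[C@H](C)C(=O)c1c(O)cc(O)cc1O | intermediate
11 | o-quinone methide from 6: 3-(benzyloxy)-6-[(E)-1-(methoxyimino)butyl]-4-methyl-2-methylidenecyclohexa-3,5-dien-1-one | C=C1C(=O)C(/C(CCC)=N/OC)=CC(C)=C1OCc1ccccc1 | intermediate (not isolated)
12 | di-O-benzyl pentaphenolic trimer bis(O-methyl oxime): (S)-1-{2,4,6-trihydroxy-3,5-bis({6-(benzyloxy)-2-hydroxy-3-[(E)-1-(methoxyimino)butyl]-5-methylphenyl}methyl)phenyl}-2-methylbutan-1-one | CCC/C(=N\OC)c1cc(C)c(OCc2ccccc2)c(Cc2c(O)c(Cc3c(OCc4ccccc4)c(C)cc(/C(CCC)=N/OC)c3O)c(O)c(C(=O)[C@@H](C)CC)c2O)c1O | intermediate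
13 | hepta-O-benzyl trimer bis(O-methyl oxime): (S)-1-{2,4,6-tris(benzyloxy)-3,5-bis({2,6-bis(benzyloxy)-3-[(E)-1-(methoxyimino)butyl]-5-methylphenyl}methyl)phenyl}-2-methylbutan-1-one | CCC/C(=N\OC)c1cc(C)c(OCc2ccccc2)c(Cc2c(OCc3ccccc3)c(Cc3c(OCc4ccccc4)c(C)cc(/C(CCC)=N/OC)c3OCc3ccccc3)c(OCc3ccccc3)c(C(=O)[C@@H](C)CC)c2OCc2ccccc2)c1OCc1ccccc1 | intermediate
14 | hepta-O-benzyl 6,6'-dimethoxy trimer bis(O-methyl oxime): (S)-1-{2,4,6-tris(benzyloxy)-3,5-bis({2,6-bis(benzyloxy)-4-methoxy-3-[(E)-1-(methoxyimino)butyl]-5-methylphenyl}methyl)phenyl}-2-methylbutan-1-one | CCC/C(=N\OC)c1c(OC)c(C)c(OCc2ccccc2)c(Cc2c(OCc3ccccc3)c(Cc3c(OCc4ccccc4)c(C)c(OC)c(/C(CCC)=N/OC)c3OCc3ccccc3)c(OCc3ccccc3)c(C(=O)[C@@H](C)CC)c2OCc2ccccc2)c1OCc1ccccc1 | intermediate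
15 | hepta-O-benzyl agrimol B: (S)-1-{2,4,6-tris(benzyloxy)-3,5-bis({2,6-bis(benzyloxy)-3-butanoyl-4-methoxy-5-methylphenyl}methyl)phenyl}-2-methylbutan-1-one | CCCC(=O)c1c(OC)c(C)c(OCc2ccccc2)c(Cc2c(OCc3ccccc3)c(Cc3c(OCc4ccccc4)c(C)c(OC)c(C(=O)CCC)c3OCc3ccccc3)c(OCc3ccccc3)c(C(=O)[C@@H](C)CC)c2OCc2ccccc2)c1OCc1ccccc1 | intermediate
16 | agrimol B: (S)-1-{3,5-bis[(3-butanoyl-2,6-dihydroxy-4-methoxy-5-methylphenyl)methyl]-2,4,6-trihydroxyphenyl}-2-methylbutan-1-one | CCCC(=O)c1c(O)c(Cc2c(O)c(Cc3c(O)c(C)c(OC)c(C(=O)CCC)c3O)c(O)c(C(=O)[C@@H](C)CC)c2O)c(O)c(C)c1OC | target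

**Step count**

Total: 10 steps. Longest linear sequence: 9 steps (steps 1, 2, 3, 4, 6, 7, 8, 9, 10 from 4-methylresorcinol); step 5 is the side branch.

**Three steps most likely to fail**

1. Step 8. Cyclopalladation may be slow, because C6–H lies between the oxime-bearing carbon and C5–CH3 and the oxime is twisted by the C2 benzyloxy group. While it lags, methanol can reduce the catalyst to palladium black and the oxidant can attack the doubly benzylic bridges; the reaction must also succeed twice in one molecule. The fallback sets out from 5 and comes back to the route at 16. It moves the same C–H methoxylation to the monomer, a simple aryl ketoxime ether without bridges, and forms the bridges last on free phenols. The remaining hydroxyl of 5 is benzylated (BnBr, K2CO3, DMF, 60 °C) to (E)-1-[2,4-bis(benzyloxy)-5-methylphenyl]butan-1-one O-methyl oxime F1. Pd(OAc)2 with PhI(OAc)2 in MeOH should then give (E)-1-[2,4-bis(benzyloxy)-6-methoxy-5-methylphenyl]butan-1-one O-methyl oxime F2. Exchange with aqueous formaldehyde and TsOH·H2O should give 1-[2,4-bis(benzyloxy)-6-methoxy-5-methylphenyl]butan-1-one F3, and hydrogenolysis (H2, Pd/C) should give 1-(2,4-dihydroxy-6-methoxy-5-methylphenyl)butan-1-one F4. A Mannich reaction (Me2NH, CH2O, EtOH) at the only free ring CH should give 1-{3-[(dimethylamino)methyl]-2,4-dihydroxy-6-methoxy-5-methylphenyl}butan-1-one F5. Heating F5 (2 equiv) with 10 in dioxane should bridge both free carbons of 10 and give 16 directly.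

2. Step 7. Benzyl bromide may alkylate the fully substituted central ring at carbon with dearomatisation, hydrogen-bonded hydroxyls may stay unetherified, and prolonged base may erode the α-stereocentre. The fallback sets out from 12 and comes back at 16. It caps the five free phenols with a hard oxocarbenium-type electrophile and unmasks them together with the ketones in one acidic operation. Treating 12 with MOMCl (iPr2NEt, CH2Cl2; then NaH, DMF, 0 °C for the hydrogen-bonded hydroxyls) should give the di-O-benzyl penta(methoxymethyl) ether bis(O-methyl oxime) F6. The methoxylation of step 8 applied to F6 should give the dimethoxylated di-O-benzyl penta(methoxymethyl) ether bis(O-methyl oxime) F7. Aqueous HCl in THF/MeOH at 50 °C should remove the five acetals, and the formaldehyde they release should take up the O-methylhydroxylamine of the two oxime ethers, to give 4,4'-di-O-benzyl agrimol B F8. Hydrogenolysis of F8 (H2, Pd/C, EtOAc/MeOH) should give 16. The cost is that partly free phenols then meet acid, which the benzyl route avoids.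

3. Step 9. The exchange may stall at the twisted, di-ortho-substituted C=N bonds, and forcing the acid may strip benzyl groups and expose the bridges. The fallback sets out from 14 and comes back at 15. It replaces hydrolytic exchange by reductive N–O cleavage. Aqueous TiCl3 buffered with NH4OAc in THF (rt to 50 °C) should cleave both N–O bonds by electron transfer from trivalent titanium to give the hepta-O-benzyl bis(N–H ketimine) F9. On stirring with dilute HCl, F9 should hydrolyse to 15 more readily than an oxime ether, because its nitrogen is more basic.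

**Further compounds**

F1 | step 8 | (E)-1-[2,4-bis(benzyloxy)-5-methylphenyl]butan-1-one O-methyl oxime | CCC/C(=N\OC)c1cc(C)c(OCc2ccccc2)cc1OCc1ccccc1
F2 | step 8 | (E)-1-[2,4-bis(benzyloxy)-6-methoxy-5-methylphenyl]butan-1-one O-methyl oxime | CCC/C(=N\OC)c1c(OC)c(C)c(OCc2ccccc2)cc1OCc1ccccc1
F3 | step 8 | 1-[2,4-bis(benzyloxy)-6-methoxy-5-methylphenyl]butan-1-one | CCCC(=O)c1c(OC)c(C)c(OCc2ccccc2)cc1OCc1ccccc1
F4 | step 8 | 1-(2,4-dihydroxy-6-methoxy-5-methylphenyl)butan-1-one | CCCC(=O)c1c(OC)c(C)c(O)cc1O
F5 | step 8 | 1-{3-[(dimethylamino)methyl]-2,4-dihydroxy-6-methoxy-5-methylphenyl}butan-1-one | CCCC(=O)c1c(OC)c(C)c(O)c(CN(C)C)c1O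
F6 | step 7 | di-O-benzyl penta(methoxymethyl) ether of 12, bis(O-methyl oxime) | CCC/C(=N\OC)c1cc(C)c(OCc2ccccc2)c(Cc2c(OCOC)c(Cc3c(OCc4ccccc4)c(C)cc(/C(CCC)=N/OC)c3OCOC)c(OCOC)c(C(=O)[C@@H](C)CC)c2OCOC)c1OCOC
F7 | step 7 | dimethoxylated di-O-benzyl penta(methoxymethyl) ether bis(O-methyl oxime) | CCC/C(=N\OC)c1c(OC)c(C)c(OCc2ccccc2)c(Cc2c(OCOC)c(Cc3c(OCc4ccccc4)c(C)c(OC)c(/C(CCC)=N/OC)c3OCOC)c(OCOC)c(C(=O)[C@@H](C)CC)c2OCOC)c1OCOC
F8 | step 7 | 4,4'-di-O-benzyl agrimol B | CCCC(=O)c1c(OC)c(C)c(OCc2ccccc2)c(Cc2c(O)c(Cc3c(OCc4ccccc4)c(C)c(OC)c(C(=O)CCC)c3O)c(O)c(C(=O)[C@@H](C)CC)c2O)c1O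
F9 | step 9 | hepta-O-benzyl bis(N–H ketimine) of 15 | CCCC(=N)c1c(OC)c(C)c(OCc2ccccc2)c(Cc2c(OCc3ccccc3)c(Cc3c(OCc4ccccc4)c(C)c(OC)c(C(=N)CCC)c3OCc3ccccc3)c(OCc3ccccc3)c(C(=O)[C@@H](C)CC)c2OCc2ccccc2)c1OCc1ccccc1
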